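## Analysis of the target

The target is a 2-aryl-4H-chromen-4-one: benzo ring A is fused through the C4a–C8a bond to the γ-pyranone ring C, and aryl ring B sits on C2. There is no stereocentre. Ring A is hexasubstituted: C5, C6, C7 and C8 each carry a methoxy group and C4a and C8a belong to ring C, so no ring A C–H is left for a late substitution. C3 carries a further methoxy group, and ring B carries a 4'-methoxy group flanked by free hydroxyls at C3' and C5'. Two phenols must therefore be told apart from six methyl ethers, so they have to travel protected; a selective late demethylation is excluded because the 5-methoxy group, peri to the C4 carbonyl, is the ether most easily lost to Lewis acids.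

The feature the route is built on is the unit C5–C6–C7–C8 of ring A. Every one of these four carbons bears one oxygen and the oxygens on C5 and C8 are para to each other, so this is a C4O4 squaric acid unit. The remaining bond of ring A, C4a=C8a, is the C5=C6 double bond of a monocyclic 4-pyranone.

Sensitive points are the γ-pyranone with a free position next to the ring oxygen (open to nucleophiles and hydroxide), 5,8-dihydroxy intermediates (air oxidation to quinones) and the electron-rich ring B (electrophilic halogenation). The difficulty is ring A: the usual flavone syntheses build ring C onto a finished ring A, so the fully oxygenated benzene has to be paid for by stepwise oxidation chemistry.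

## Retrosynthetic reasoning

The target 17 is traced back to its bis(methoxymethyl) ether 16. The two acetal C–O bonds on ring B are cut last because acetal cleavage by dilute protic acid leaves all six aryl methyl ethers alone, the peri 5-methoxy group included.

Compound 16 is traced back to the 5,8-hydroquinone 15 by cutting the two O–CH3 bonds at C5 and C8. This is gained for nothing in strategy terms: the two oxygens that the key step leaves as free phenols are exactly the two that still lack a methyl group, while the ring B oxygens are masked.

The key disconnection is made in 15. Ring A is cut at C8–C8a and at C4a–C5, which removes C5–C8 with their four oxygens as one unit and leaves a monocyclic 2-aryl-3-methoxy-4-pyranone. In the forward direction the C8–C8a bond is formed by the electrocyclic cascade of the hydroxycyclobutenone 12, in which the C4a–C5 bond is already present. Ring A with all six substituents is thus created in one thermal operation from a precursor that contains no benzene ring A at all. The cut is made here and not in ring C because ring C chemistry leaves the hard part, the hexasubstituted ring A, untouched. A further gain is constitutional: because the oxygens at C5 and C8 end up equivalent in 15, the same product results whichever of the two pyranone carbons carries the four-membered ring.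

Compound 12 is cut at the bond between the carbinol carbon and the pyranone, giving the squarate 10 as electrophile and a C5-metalated pyranone derived from the iodide 9. Halogen–metal exchange is chosen over direct deprotonation so that the nucleophile is formed completely and cold, in the absence of unmetalated pyranone with its free Michael position.

Iodide 9 is traced back to pyranone 7 by a C–H to C–I exchange at the only C–H that flanks the carbonyl. A deprotonative method is preferred to an electrophilic one because ring B is the more electron-rich arene.

Pyranone 7 is cut at the C2–C1' bond into the bromopyranone 6 and the boronate 3. The C2–Br bond of 6 is a vinylogous acyl bromide and so a good partner for cross-coupling; making this bond early keeps the later steps linear and short.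

Bromopyranone 6 goes back through the enol 5 to the commercial hydroxypyranone 4, which already contains ring C with its C3 oxygen; the enol hydroxyl directs the halogen to C2 before it is methylated. Boronate 3 goes back through the bis-acetal 2 to the commercial diol 1: the only ring C–H of 2 that is not ortho to a substituent is the one para to the methoxy group, which is where ring B must be joined.

## Alternatives that were turned down

Alternative 1: The textbook route cuts ring C at O1–C2 and at the C2–C3 aldol bond. Forward: Claisen–Schmidt condensation of 2'-hydroxy-3',4',5',6'-tetramethoxyacetophenone A1 with 3,5-bis(benzyloxy)-4-methoxybenzaldehyde A2 gives the chalcone A3, Algar–Flynn–Oyamada oxidation gives the flavonol A4, and methylation and hydrogenolysis follow. It was turned down for two reasons. First, the key step builds only ring C, and A1 is itself a hexasubstituted, pentaoxygenated benzene that must be assembled by several successive substitutions and oxidations of a simpler phenol. Second, in A3 the methoxy group ortho to the carbonyl (the future 5-methoxy group) twists the enone out of plane, a situation in which the oxidative cyclization is known to turn towards closure of the five-membered benzofuranone ring instead of the pyranone.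

Alternative 2: Ring C is cut at C4–C4a, C3–C4 and O1–C2. Forward: a palladium-catalysed carbonylative Sonogashira annulation of 2-iodo-3,4,5,6-tetramethoxyphenol A5 with the ring B alkyne A6 gives the flavone A7. It was turned down because A7 lacks the C3 oxygen, which would cost a later C3 metalation, oxidation and methylation. A5 is again a hexasubstituted benzene that has to be made stepwise. Oxidative addition into an electron-rich aryl iodide with two ortho substituents is slow, and the alkynone intermediate can close in the five-membered mode.

Alternative 3: The C8–O and C6–O bonds of ring A are cut. Forward: a phloroglucinol-derived 5-hydroxy-3,7-dimethoxyflavone A8 is hydroxylated at C8, para to the 5-hydroxyl, by an Elbs oxidation (or its anodic counterpart) to the 5,8-dihydroxyflavone A9, and a second nuclear oxidation then has to bring in the C6 oxygen. It was turned down because the para-hydroxylation stops at low conversion, and the C6 oxygen has no para-hydroxyl to direct it. The hydroquinone A9 and the electron-rich ring B are more easily oxidized than A8 under the same conditions. A8 itself still needs a full classical flavonol synthesis.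

Key step: step 8

Assumption: 2-methoxybenzene-1,3-diol (1), 3-hydroxy-4H-pyran-4-one (4) and dimethyl squarate (10) are taken as commercial. The only stereocentre the route creates (the carbinol carbon of 12, racemic) is erased in step 8.

## Route

Step 1
Reactants: 1 2-methoxybenzene-1,3-diol
Product: 2 2-methoxy-1,3-bis(methoxymethoxy)benzene
Conditions: MOMCl, iPr2NEt, CH2Cl2, 0 °C to rt
Reagents that add atoms: chloromethyl methyl ether, COCCl
Why: Acetal ether formation on both phenols; methoxymethyl groups have no aryl C–H to compete in step 2, survive bases, organometallics and 110 °C, and are removed at the end by acid that leaves aryl methyl ethers alone.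

Step 2
Reactants: 2 2-methoxy-1,3-bis(methoxymethoxy)benzene
Product: 3 2-[4-methoxy-3,5-bis(methoxymethoxy)phenyl]-4,4,5,5-tetramethyl-1,3,2-dioxaborolane
Conditions: [Ir(OMe)(cod)]2 (cat.), 4,4'-di-tert-butyl-2,2'-bipyridine (cat.), B2pin2, THF, 80 °C
Reagents that add atoms: bis(pinacolato)diboron, CC1(C)OB(OC1(C)C)B1OC(C)(C)C(C)(C)O1
Why: Iridium-catalysed aromatic C–H borylation is governed by sterics; C5 is the only ring C–H not ortho to a substituent, so boron should enter para to the methoxy group.

Step 3
Reactants: 4 3-hydroxy-4H-pyran-4-one
Product: 5 2-bromo-3-hydroxy-4H-pyran-4-one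
Conditions: NBS (1.0 equiv), MeCN, 0 °C to rt
Reagents that add atoms: N-bromosuccinimide, O=C1CCC(=O)N1Br
Why: Electrophilic bromination of the enol at C2, the carbon ortho to the enol hydroxyl (the α-carbon of the tautomeric 3,4-dione), which is where 3-hydroxy-4-pyranones take up electrophiles; one equivalent at low temperature should limit a second bromination.

Step 4
Reactants: 5 2-bromo-3-hydroxy-4H-pyran-4-one
Product: 6 2-bromo-3-methoxy-4H-pyran-4-one
Conditions: MeI, K2CO3, acetone, 40 °C
Reagents that add atoms: iodomethane, CI
Why: Williamson O-methylation of the acidic enol installs the future C3 methoxy group and removes the acidic proton before the coupling.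

Step 5
Reactants: 6 2-bromo-3-methoxy-4H-pyran-4-one; 3 2-[4-methoxy-3,5-bis(methoxymethoxy)phenyl]-4,4,5,5-tetramethyl-1,3,2-dioxaborolane
Product: 7 3-methoxy-2-[4-methoxy-3,5-bis(methoxymethoxy)phenyl]-4H-pyran-4-one
Conditions: Pd(PPh3)4 (cat.), CsF, DME, 80 °C
Reagents that add atoms: none
Why: Suzuki–Miyaura coupling; the C2–Br bond is a vinylogous acyl bromide that adds readily to zerovalent palladium, and fluoride activation without water spares the pyranone from ring opening by hydroxide.

Step 6
Reactants: 7 3-methoxy-2-[4-methoxy-3,5-bis(methoxymethoxy)phenyl]-4H-pyran-4-one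
Product: 9 5-iodo-3-methoxy-2-[4-methoxy-3,5-bis(methoxymethoxy)phenyl]-4H-pyran-4-one, via bis(pyranonyl)zinc 8 (not isolated)
Conditions: Zn(TMP)2·2MgCl2·2LiCl (0.6 equiv; TMP = 2,2,6,6-tetramethylpiperidide), THF, −20 °C to rt; then I2, THF, 0 °C
Reagents that add atoms: iodine, II
Why: Directed deprotonative zincation followed by iodolysis: MgCl2 bound to the pyranone carbonyl should steer the amide to the only C–H that flanks it (C5), the diorganozinc is too weak a nucleophile to attack the free C6 position of unreacted 7, and iodine enters at the metalated carbon without touching the electron-rich ring B.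

Step 7
Reactants: 9 5-iodo-3-methoxy-2-[4-methoxy-3,5-bis(methoxymethoxy)phenyl]-4H-pyran-4-one; 10 dimethyl squarate (3,4-dimethoxycyclobut-3-ene-1,2-dione)
Product: 12 rac-4-hydroxy-2,3-dimethoxy-4-{5-methoxy-6-[4-methoxy-3,5-bis(methoxymethoxy)phenyl]-4-oxo-4H-pyran-3-yl}cyclobut-2-en-1-one, via pyranonylmagnesium chloride 11 (not isolated)
Conditions: iPrMgCl·LiCl, THF, −78 °C; then cannulation into 10, THF, −78 °C; aq. NH4Cl, −78 °C
Reagents that add atoms: none
Why: Iodine–magnesium exchange at an sp2 carbon next to a carbonyl is fast at −78 °C and should outrun addition of the reagent to C6; the alkenyl Grignard then adds 1,2 to one carbonyl of the squarate (the alkoxide formed deactivates the second) to give the tertiary alcohol as a racemate whose stereocentre is erased in step 8.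

Step 8
Reactants: 12 rac-4-hydroxy-2,3-dimethoxy-4-{5-methoxy-6-[4-methoxy-3,5-bis(methoxymethoxy)phenyl]-4-oxo-4H-pyran-3-yl}cyclobut-2-en-1-one
Product: 15 5,8-dihydroxy-3,6,7-trimethoxy-2-[4-methoxy-3,5-bis(methoxymethoxy)phenyl]-4H-chromen-4-one, via dienylketene 13 (not isolated), via cyclohexadienone 14 (not isolated)
Conditions: degassed toluene (0.02 M), 110 °C, Ar
Reagents that add atoms: none
Why: Heating opens the cyclobutenone by a conrotatory 4π electrocyclic cleavage of its C1–C4 bond; the hydroxyl group, as the donor on C4, turns outward, so the pyranonyl group turns inward and the (Z)-dienylketene 13 forms with the pyranone next to the ketene carbon. A thermal disrotatory 6π electrocyclization of the ketene C=C, the enol C=C and the pyranone C5=C6 bond then joins the ketene carbon to pyranone C6 (the future C8–C8a bond) and closes the six-membered carbocycle, ring A, as the cyclohexadienone 14. Enolization of 14 moves the hydrogen from C8a to the oxygen on C8 and gives the aromatic hydroquinone 15, in which the four squarate carbons have become C5, C6, C7 and C8 with their four oxygens in place. The closest known reaction type is the Moore rearrangement of 4-alkenyl- and 4-aryl-4-hydroxycyclobutenones to hydroquinones. No stereocentre survives: the carbinol centre of 12 becomes sp2 in 13 and the C8a centre of 14 is lost on aromatization. The step needs ring closure at carbon to win over addition of the hydroxyl group to the ketene; outward rotation places the hydroxyl trans to the ketene, and its hydrogen bond to the pyranone C4 carbonyl holds C6, not C4, on the ketene side. The regiochemistry cannot go astray, because C6 is the only free terminus and because the 5,8-dioxygenation pattern would be the same whichever pyranone carbon carried the four-membered ring.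

Step 9
Reactants: 15 5,8-dihydroxy-3,6,7-trimethoxy-2-[4-methoxy-3,5-bis(methoxymethoxy)phenyl]-4H-chromen-4-one
Product: 16 3,5,6,7,8-pentamethoxy-2-[4-methoxy-3,5-bis(methoxymethoxy)phenyl]-4H-chromen-4-one
Conditions: Me2SO4 (excess), K2CO3, degassed acetone, reflux, Ar
Reagents that add atoms: dimethyl sulfate, COS(=O)(=O)OC
Why: Williamson methylation of both phenols; the hydrogen-bonded 5-hydroxyl needs excess reagent and prolonged reflux, the usual forcing conditions for 5-hydroxyflavones, exclusion of air keeps the hydroquinone from going to the quinone, and the acetals are inert to base.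

Step 10
Reactants: 16 3,5,6,7,8-pentamethoxy-2-[4-methoxy-3,5-bis(methoxymethoxy)phenyl]-4H-chromen-4-one
Product: 17 2-(3,5-dihydroxy-4-methoxyphenyl)-3,5,6,7,8-pentamethoxy-4H-chromen-4-one (3',5'-dihydroxy-3,5,6,7,8,4'-hexamethoxyflavone)
Conditions: conc. HCl (cat.), MeOH, 50 °C
Reagents that add atoms: none
Why: Acid-catalysed acetal exchange with methanol frees the two ring B phenols; aryl methyl ethers, the peri 5-methoxy group included, are stable to dilute protic acid.

## Compound list

1 | 2-methoxybenzene-1,3-diol | COc1c(O)cccc1O | starting material
2 | 2-methoxy-1,3-bis(methoxymethoxy)benzene | COCOc1cccc(OCOC)c1OC | intermediate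
3 | 2-[4-methoxy-3,5-bis(methoxymethoxy)phenyl]-4,4,5,5-tetramethyl-1,3,2-dioxaborolane | COCOc1cc(B2OC(C)(C)C(C)(C)O2)cc(OCOC)c1OC | intermediate
4 | 3-hydroxy-4H-pyran-4-one (pyromeconic acid) | O=c1ccocc1O | starting material
5 | 2-bromo-3-hydroxy-4H-pyran-4-one | O=c1ccoc(Br)c1O | intermediate
6 | 2-bromo-3-methoxy-4H-pyran-4-one | COc1c(Br)occc1=O | intermediate
7 | 3-methoxy-2-[4-methoxy-3,5-bis(methoxymethoxy)phenyl]-4H-pyran-4-one | COCOc1cc(-c2occc(=O)c2OC)cc(OCOC)c1OC | intermediate
8 | bis{5-methoxy-6-[4-methoxy-3,5-bis(methoxymethoxy)phenyl]-4-oxo-4H-pyran-3-yl}zinc (MgCl2/LiCl complex, not isolated) | COCOc1cc(-c2occ([Zn]c3coc(-c4cc(OCOC)c(OC)c(OCOC)c4)c(OC)c3=O)c(=O)c2OC)cc(OCOC)c1OC | intermediate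
9 | 5-iodo-3-methoxy-2-[4-methoxy-3,5-bis(methoxymethoxy)phenyl]-4H-pyran-4-one | COCOc1cc(-c2occ(I)c(=O)c2OC)cc(OCOC)c1OC | intermediate
10 | dimethyl squarate (3,4-dimethoxycyclobut-3-ene-1,2-dione) | COC1=C(OC)C(=O)C1=O | starting material
11 | {5-methoxy-6-[4-methoxy-3,5-bis(methoxymethoxy)phenyl]-4-oxo-4H-pyran-3-yl}magnesium chloride (LiCl complex, not isolated) | COCOc1cc(-c2occ([Mg]Cl)c(=O)c2OC)cc(OCOC)c1OC | intermediate
12 | rac-4-hydroxy-2,3-dimethoxy-4-{5-methoxy-6-[4-methoxy-3,5-bis(methoxymethoxy)phenyl]-4-oxo-4H-pyran-3-yl}cyclobut-2-en-1-one | COC1=C(OC)C(O)(c2coc(-c3cc(OCOC)c(OC)c(OCOC)c3)c(OC)c2=O)C1=O | intermediate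
13 | (3Z)-4-hydroxy-2,3-dimethoxy-4-{5-methoxy-6-[4-methoxy-3,5-bis(methoxymethoxy)phenyl]-4-oxo-4H-pyran-3-yl}buta-1,3-dien-1-one (not isolated) | O=C=C(OC)/C(OC)=C(/O)c1coc(-c2cc(OCOC)c(OC)c(OCOC)c2)c(OC)c1=O | intermediate
14 | rac-5-hydroxy-3,6,7-trimethoxy-2-[4-methoxy-3,5-bis(methoxymethoxy)phenyl]-8aH-chromene-4,8-dione (not isolated) | O=C1C(OC)=C(OC)C(O)=C2C(=O)C(OC)=C(c3cc(OCOC)c(OC)c(OCOC)c3)OC12 | intermediate
15 | 5,8-dihydroxy-3,6,7-trimethoxy-2-[4-methoxy-3,5-bis(methoxymethoxy)phenyl]-4H-chromen-4-one | COCOc1cc(-c2oc3c(O)c(OC)c(OC)c(O)c3c(=O)c2OC)cc(OCOC)c1OC | intermediate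
16 | 3,5,6,7,8-pentamethoxy-2-[4-methoxy-3,5-bis(methoxymethoxy)phenyl]-4H-chromen-4-one | COCOc1cc(-c2oc3c(OC)c(OC)c(OC)c(OC)c3c(=O)c2OC)cc(OCOC)c1OC | intermediate
17 | 2-(3,5-dihydroxy-4-methoxyphenyl)-3,5,6,7,8-pentamethoxy-4H-chromen-4-one | COc1c(O)cc(-c2oc3c(OC)c(OC)c(OC)c(OC)c3c(=O)c2OC)cc1O | target

## Step count and least certain steps

Total: 10 steps. Longest linear sequence: 8 steps (steps 3 to 10, from 4 to 17); the two-step branch to boronate 3 joins at step 5.

Step 8 (key step). What may go wrong is diversion of the dienylketene before ring closure: closure onto the electron-poor C6 terminus may be slow, a ketene whose hydroxyl has come cis to it can lactonize to a butenolide, and the hydroquinone may oxidize in air during isolation. The fallback sets out from 12 and returns at 16; it changes the precursor and the product of the cascade. The tertiary hydroxyl of 12 would be methylated under neutral conditions (MeI, Ag2O) to 2,3,4-trimethoxy-4-{5-methoxy-6-[4-methoxy-3,5-bis(methoxymethoxy)phenyl]-4-oxo-4H-pyran-3-yl}cyclobut-2-en-1-one F1. Thermolysis of F1 in toluene should then give, by the same ring opening and 6π closure, the monophenol 8-hydroxy-3,5,6,7-tetramethoxy-2-[4-methoxy-3,5-bis(methoxymethoxy)phenyl]-4H-chromen-4-one F2. In this variant the ketene has no internal hydroxyl to trap it, the product is no hydroquinone, and the hindered C5 oxygen is methylated before ring A exists. Methylation of the one unhindered phenol of F2 (MeI, K2CO3) leads to 16. If closure at C6 itself proves slow, the C6-linked isomer described under step 7 offers closure at the nucleophilic C5 instead.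

Step 7. What may go wrong is loss of the C5-magnesiated pyranone before it meets the squarate: the ring oxygen stands anti to the C–Mg bond across C5=C6, so β-elimination can open the ring, and the exchange reagent may add to C6 instead of exchanging. The fallback sets out from 7 and returns at 15; it moves the four-membered ring to the other pyranone carbon. Kinetic lithiation of 7 at the C–H next to the ring oxygen (LiTMP with ZnCl2·2LiCl present as an in situ trap, −78 °C) and iodolysis would give 6-iodo-3-methoxy-2-[4-methoxy-3,5-bis(methoxymethoxy)phenyl]-4H-pyran-4-one F3. Iodine–magnesium exchange on F3 gives a C6 carbanion that has no β-leaving group, and its addition to 10 gives rac-4-hydroxy-2,3-dimethoxy-4-{5-methoxy-6-[4-methoxy-3,5-bis(methoxymethoxy)phenyl]-4-oxo-4H-pyran-2-yl}cyclobut-2-en-1-one F4. Thermolysis of F4 closes the ketene onto the nucleophilic C5 (forming the C4a–C5 bond instead of C8–C8a) and, after enolization, should give the same hydroquinone 15.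

Step 6. What may go wrong is metalation at the wrong C–H: at C6 next to the ring oxygen, or on ring B at the positions flanked by an acetal oxygen. A C6 iodide would still funnel into 15 by the path just described, so only ring B metalation is harmful. The fallback sets out from 7 and returns at 9 without new compounds: an amine-promoted electrophilic α-iodination (I2, pyridine, CH2Cl2). Pyridine adds reversibly at C6, the enolate so formed is iodinated at C5 and the amine is expelled, a nucleophile-triggered path that molecular iodine cannot take on ring B.

Step 9. What may go wrong is incomplete alkylation of the hydrogen-bonded 5-hydroxyl and oxidation of the hydroquinone to the 5,8-quinone under basic conditions. The fallback sets out from 15 and returns at 16; it goes through the quinone on purpose. Oxidation of 15 (Ag2O or air) would give the stable, purifiable 3,6,7-trimethoxy-2-[4-methoxy-3,5-bis(methoxymethoxy)phenyl]-4H-chromene-4,5,8-trione F5. Reductive methylation of F5 in one flask (Na2S2O4, then Me2SO4 and KOH under phase-transfer conditions) would give 16.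

## Further compounds

F1 | step 8 | 2,3,4-trimethoxy-4-{5-methoxy-6-[4-methoxy-3,5-bis(methoxymethoxy)phenyl]-4-oxo-4H-pyran-3-yl}cyclobut-2-en-1-one (racemic) | COC1=C(OC)C(OC)(c2coc(-c3cc(OCOC)c(OC)c(OCOC)c3)c(OC)c2=O)C1=O
F2 | step 8 | 8-hydroxy-3,5,6,7-tetramethoxy-2-[4-methoxy-3,5-bis(methoxymethoxy)phenyl]-4H-chromen-4-one | COCOc1cc(-c2oc3c(O)c(OC)c(OC)c(OC)c3c(=O)c2OC)cc(OCOC)c1OC
F3 | step 7 | 6-iodo-3-methoxy-2-[4-methoxy-3,5-bis(methoxymethoxy)phenyl]-4H-pyran-4-one | COCOc1cc(-c2oc(I)cc(=O)c2OC)cc(OCOC)c1OC
F4 | step 7 | rac-4-hydroxy-2,3-dimethoxy-4-{5-methoxy-6-[4-methoxy-3,5-bis(methoxymethoxy)phenyl]-4-oxo-4H-pyran-2-yl}cyclobut-2-en-1-one | COC1=C(OC)C(O)(c2cc(=O)c(OC)c(-c3cc(OCOC)c(OC)c(OCOC)c3)o2)C1=O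
F0 | step 6 | none | none
F5 | step 9 | 3,6,7-trimethoxy-2-[4-methoxy-3,5-bis(methoxymethoxy)phenyl]-4H-chromene-4,5,8-trione | COC1=C(OC)C(=O)c2c(C1=O)oc(-c1cc(OCOC)c(OC)c(OCOC)c1)c(OC)c2=O
A1 | alternative 1 | 2'-hydroxy-3',4',5',6'-tetramethoxyacetophenone | CC(=O)c1c(O)c(OC)c(OC)c(OC)c1OC
A2 | alternative 1 | 3,5-bis(benzyloxy)-4-methoxybenzaldehyde | COc1c(OCc2ccccc2)cc(C=O)cc1OCc1ccccc1
A3 | alternative 1 | (E)-3-[3,5-bis(benzyloxy)-4-methoxyphenyl]-1-(2-hydroxy-3,4,5,6-tetramethoxyphenyl)prop-2-en-1-one | COc1c(OCc2ccccc2)cc(/C=C/C(=O)c2c(O)c(OC)c(OC)c(OC)c2OC)cc1OCc1ccccc1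
A4 | alternative 1 | 2-[3,5-bis(benzyloxy)-4-methoxyphenyl]-3-hydroxy-5,6,7,8-tetramethoxy-4H-chromen-4-one | COc1c(OCc2ccccc2)cc(-c2oc3c(OC)c(OC)c(OC)c(OC)c3c(=O)c2O)cc1OCc1ccccc1
A5 | alternative 2 | 2-iodo-3,4,5,6-tetramethoxyphenol | Oc1c(I)c(OC)c(OC)c(OC)c1OC
A6 | alternative 2 | 5-ethynyl-2-methoxy-1,3-bis(methoxymethoxy)benzene | COCOc1cc(C#C)cc(OCOC)c1OC
A7 | alternative 2 | 5,6,7,8-tetramethoxy-2-[4-methoxy-3,5-bis(methoxymethoxy)phenyl]-4H-chromen-4-one | COCOc1cc(-c2cc(=O)c3c(OC)c(OC)c(OC)c(OC)c3o2)cc(OCOC)c1OC
A8 | alternative 3 | 5-hydroxy-3,7-dimethoxy-2-[4-methoxy-3,5-bis(methoxymethoxy)phenyl]-4H-chromen-4-one | COCOc1cc(-c2oc3cc(OC)cc(O)c3c(=O)c2OC)cc(OCOC)c1OC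
A9 | alternative 3 | 5,8-dihydroxy-3,7-dimethoxy-2-[4-methoxy-3,5-bis(methoxymethoxy)phenyl]-4H-chromen-4-one | COCOc1cc(-c2oc3c(O)c(OC)cc(O)c3c(=O)c2OC)cc(OCOC)c1OC
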